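At early times the birch run gives a first reading of isomer of the product A of 1.6%, with a scatter of 1 percentage point. Single ratios are therefore weak, and I pool the readings.

| flask | starting material | free catalyst | remark | time |
|---|---|---|---|---|
| birch | 2.1 M | 4.2 mM | the very flask that is asked about, followed so far |  |
| flask | 2.1 M | 4.2 mM |  | 3.0 d |

birch run (percent of the starting material charged)

| time / h | target / % | isomer of the product A / % |
|---|---|---|
| 2.50 | 5.3 | 1.6 |
| 5.00 | 9.1 | 1.9 |
| 8.00 | 13.0 | 1.1 |
| 10.0 | 16.7 | 4.2 |
| 12.0 | 19.0 | 6.2 |
| 15.0 | 24.0 | 3.9 |

(standard deviation of a reading: 1 percentage point)

* ratio of target to isomer of the product A at 50 min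
* ratio of target to isomer of the product A at 8.0 h
* ratio of target to isomer of the product A at 3.0 d
* which of target and isomer of the product A there is more of at 3.0 d



Pooled over the birch run up to 8.00 h, c(target)/c(isomer of the product A) reads 5.96; pooled from 10.0 h on, it reads 4.17. In logarithms against the mean times, this gives 0.408, which I call the lag slope: the powers of ten the ratio loses per power of ten of time. It is a rough reading, since the earlier isomer readings sum to 4.60% and each is good to 1 point. Still, a positive slope suggests an induction period for isomer of the product A.

Time is the first setting, and as a power law the slope gives me 12.6 at 50 min, 4.98 at 8.0 h and 2.03 at 3.0 d, so in my reckoning target stays ahead. Next comes the charge of starting material: the readings are percentages of the charge, so if each step is first order in the organic species, the ratio stays put. Last comes the catalyst charge: if free catalyst feeds isomer of the product A, more of it should shorten the lag and lower the ratio at 50 min.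

The forecast, holding that “there is no clear lag”, gives 4.7, 4.6 and 4.3 with target ahead, where my ratio at 50 min is higher and my ratio at 3.0 d lower.

The flask gives 17.0, 5.21 and 3.62, with target ahead at 44.0% against 12.2%.

    starting material ⇌ target (K = 1.30, k = 3.30 × 10⁻⁴ min⁻¹)
    target + free catalyst ⇌ isomer of the product A + free catalyst, rate k2*[free catalyst]*[target] forward; the back reaction follows from the equilibrium constant (K = 0.380, k = 0.0670 M⁻¹ min⁻¹)
    isomer of the product A ⇌ isomer of the product B (K = 0.520, k = 0.00400 min⁻¹)
    isomer of the product B ⇌ starting material (k = 4.40 × 10⁻⁴ min⁻¹)
    free catalyst → spent catalyst (k = 0.0140 min⁻¹)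

In this flask, isomer of the product A and isomer of the product B relax towards each other by their own step alone, both ways together, with a half-life of 0.988 h, longer than 50 min and shorter than 8.0 h, and across that span the ratios of this flask give a lag slope of 0.523. Carried back from 8.0 h, my slope turns the 5.06 of the neighbour charged with 0.017 M of free catalyst into 12.7 at 50 min, and that neighbour stands at 14.2.

The runs were computed for an exercise; noise was put on by code.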